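**Retrosynthetic overview**
1. Target 25 ⇐ late epoxidation of the C1=C10 alkene of triene lactone 24 ⇐ Mitsunobu esterification (inversion at C8) of alcohol 20 with epoxy acid 23 (Sharpless route from tiglyl alcohol).
2. γ-Lactone ⇐ 1,2-reduction/lactonisation of the ten-membered trienone ester 17.
3. Ten-membered ring ⇐ key ring expansion (7 → 10): a zinc Barbier closure of a five-membered ring onto cycloheptadienone 15, then Grob fragmentation of the shared C6–C10 bond. This makes E-C1=C10 and releases the Z,Z-dienone.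
4. Cycloheptadienone ⇐ bridge opening and dianion alkylation of the [4+3] adduct of 2-methylfuran with an oxyallyl cation; side arm from (R)-but-3-ene-1,2-diol and methyl acrylate.
5. Ring order: oxabicycle → seven-membered dienone → transient 5/7 bicycle → ten-membered ring → lactone → epoxide.

Assumptions: germacrane numbering (C1–C15) is used for the ring carbons throughout. Compounds 3–5 are racemic; 9–16 are 1:1 pairs that differ only at the ring centres C1/C10 and are drawn as one isomer, because both centres become sp2 in step 8. 1,1,3,3-Tetrabromoacetone and (R)-but-3-ene-1,2-diol are taken as commercial.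

Step 1
Reactants: 1 2-methylfuran; 2 1,1,3,3-tetrabromopropan-2-one
Product: 4 rac-1-methyl-8-oxabicyclo[3.2.1]oct-6-en-3-one, via dibromo cycloadduct 3 (not isolated)
Conditions: Zn, B(OEt)3, THF, rt; then Zn–Cu, NH4Cl, MeOH, rt
Reagents that add atoms: none
Why: [4+3] cycloaddition of the zinc-generated oxyallyl cation to the furan gives a single regioisomer because the cation is symmetrical, and reductive debromination follows; the bicycle fixes the relative configuration.

Step 2
Reactants: 4 rac-1-methyl-8-oxabicyclo[3.2.1]oct-6-en-3-one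
Product: 5 rac-2,5-dimethyl-8-oxabicyclo[3.2.1]oct-6-en-3-one
Conditions: LDA, THF, −78 °C; MeI, −78 → −40 °C
Reagents that add atoms: iodomethane CI
Why: Kinetic enolate alkylation; LDA removes the exo proton of the CH2 remote from the bridgehead methyl and MeI enters on the exo face, so the new methyl is syn to the oxygen bridge.

Step 3
Reactants: 6 (R)-but-3-ene-1,2-diol
Product: 8 (R)-2-(tert-butyldimethylsilyloxy)but-3-en-1-yl triflate, via hydroxy triflate 7 (not isolated)
Conditions: Tf2O, 2,6-lutidine, CH2Cl2, −78 °C; then TBSOTf, −78 → −40 °C; used cold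
Reagents that add atoms: triflic anhydride O=S(=O)(OS(=O)(=O)C(F)(F)F)C(F)(F)F; tert-butyldimethylsilyl triflate CC(C)(C)[Si](C)(C)OS(=O)(=O)C(F)(F)F
Why: Primary-selective O-triflation followed by O-silylation of the secondary hydroxyl; the stereocentre of 6 is not touched.

Step 4
Reactants: 5 rac-2,5-dimethyl-8-oxabicyclo[3.2.1]oct-6-en-3-one; 8 (R)-2-(tert-butyldimethylsilyloxy)but-3-en-1-yl triflate
Product: 11 cycloheptadienone mesylate, via dilithium enolate alkoxide 9 (not isolated), via C-alkylated lithium alkoxide 10 (not isolated)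
Conditions: LDA (2.3 equiv), THF, −78 → 0 °C; 8, −78 → −30 °C; MsCl, −78 → 0 °C
Reagents that add atoms: methanesulfonyl chloride CS(=O)(=O)Cl
Why: LDA takes the remaining methylene proton, warming opens the oxygen bridge by E1cB β-elimination at the tertiary C–O bond, and the β-oxido enolate 9 is C-alkylated trans to the alkoxide (Fráter–Seebach-type dianion alkylation), so methyl and oxygen end up cis; O-mesylation then installs the nucleofuge.

Step 5
Reactants: 11 cycloheptadienone mesylate
Product: 12 α-silyloxy aldehyde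
Conditions: OsO4 (2 mol %), NaIO4, 2,6-lutidine, dioxane/H2O, 0 °C → rt
Reagents that add atoms: sodium periodate [Na+].[O-]I(=O)(=O)=O
Why: Johnson–Lemieux oxidative cleavage is selective for the monosubstituted alkene over the electron-poor dienone; no stereocentre is affected.

Step 6
Reactants: 12 α-silyloxy aldehyde; 13 methyl acrylate
Product: 14 Baylis–Hillman adduct
Conditions: DABCO, MeOH, rt, 48 h
Reagents that add atoms: none
Why: Morita–Baylis–Hillman reaction of a reactive α-oxygenated aldehyde; the new carbinol centre (both epimers) is erased in step 7.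

Step 7
Reactants: 14 Baylis–Hillman adduct
Product: 15 (Z)-allylic bromide
Conditions: NBS, Me2S, CH2Cl2, 0 °C → rt
Reagents that add atoms: N-bromosuccinimide O=C1CCC(=O)N1Br
Why: Corey–Kim activation and SN2′ bromide delivery (allylic transposition) give the thermodynamically preferred (Z)-2-(bromomethyl)enoate.

Step 8
Reactants: 15 (Z)-allylic bromide
Product: 17 ten-membered trienone ester, via bicyclic zinc alkoxide 16 (not isolated)
Conditions: Zn dust (TMSCl-activated), LiCl, THF, 0 → 25 °C, 0.02 M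
Reagents that add atoms: none
Why: Proposed new method: zinc insertion gives a 2-(methoxycarbonyl)allylzinc that adds through C7 to the C6 ketone in a five-membered ring closure; this turns the cross-conjugated, deactivated C1 mesylate into a dienylic mesylate anti-periplanar to the C6–C10 bond, so alkoxide 16 undergoes Grob fragmentation to the ten-membered ring with E-C1=C10 (methyl and mesylate cis) and the ring-held Z,Z-diene, while A1,3 strain at C8 places C7 trans to OTBS (7R); closest known reactions are the SmI2 Barbier cyclisation/Grob fragmentation of saturated keto mesylates and the Wharton fragmentation.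

Step 9
Reactants: 17 ten-membered trienone ester
Product: 19 silyl-protected triene lactone, via allylic alcohol ester 18 (not isolated)
Conditions: NaBH4, CeCl3·7H2O, MeOH, −78 → 0 °C; then 2-hydroxypyridine (cat.), PhMe, 40 °C
Reagents that add atoms: none
Why: Luche 1,2-reduction with Felkin–Anh attack anti to the C7 alkenyl group sets C6 (R), and the alcohol lactonises to the trans-fused α-methylene γ-lactone.

Step 10
Reactants: 19 silyl-protected triene lactone
Product: 20 8-epi alcohol
Conditions: HF·pyridine, THF/pyridine, 0 °C → rt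
Reagents that add atoms: none
Why: Fluoride-mediated desilylation; no stereocentre changes.

Step 11
Reactants: 21 (E)-2-methylbut-2-en-1-ol
Product: 22 (2R,3R)-epoxy alcohol
Conditions: Ti(OiPr)4, D-(−)-DIPT, t-BuOOH, 4 Å MS, CH2Cl2, −20 °C
Reagents that add atoms: tert-butyl hydroperoxide CC(C)(C)OO
Why: Sharpless asymmetric epoxidation; D-(−)-tartrate gives the (2R,3R)-epoxide (L-(+)-tartrate gives 2S,3S).

Step 12
Reactants: 22 (2R,3R)-epoxy alcohol
Product: 23 (2S,3R)-2,3-dimethyloxirane-2-carboxylic acid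
Conditions: RuCl3 (cat.), NaIO4, MeCN/EtOAc/H2O, 0 °C → rt
Reagents that add atoms: sodium periodate [Na+].[O-]I(=O)(=O)=O
Why: Sharpless RuO4 oxidation of the primary alcohol to the acid leaves the epoxide intact (the descriptor at C2 changes by priority only).

Step 13
Reactants: 20 8-epi alcohol; 23 (2S,3R)-2,3-dimethyloxirane-2-carboxylic acid
Product: 24 triene lactone ester
Conditions: PPh3, DIAD, PhMe, 0 °C → rt
Reagents that add atoms: none
Why: Mitsunobu esterification proceeds with SN2 inversion at C8, turning 8S into the required 8R ester.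

Step 14
Reactants: 24 triene lactone ester
Product: 25 CNP0122107.1
Conditions: m-CPBA (1.05 equiv), NaHCO3, CH2Cl2, −20 °C
Reagents that add atoms: m-chloroperbenzoic acid O=C(OO)c1cccc(Cl)c1
Why: Prilezhaev epoxidation; the trisubstituted C1=C10 alkene remote from the lactone oxygen is the most electron-rich, and attack on the exposed outer face of the E-alkene is expected to give the trans (1R,10R)-epoxide, as in related germacranolides.

**Compound list**
1 | 2-methylfuran | Cc1ccco1 | starting material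
2 | 1,1,3,3-tetrabromopropan-2-one | O=C(C(Br)Br)C(Br)Br | starting material
3 | rac-2,4-dibromo-1-methyl-8-oxabicyclo[3.2.1]oct-6-en-3-one (both Br anti to the O bridge) | C[C@]12[C@@H](Br)C(=O)[C@@H](Br)[C@H](O1)C=C2 | intermediate
4 | rac-(1R,5S)-1-methyl-8-oxabicyclo[3.2.1]oct-6-en-3-one | C[C@]12CC(=O)C[C@H](O1)C=C2 | intermediate
5 | rac-(1R,2R,5R)-2,5-dimethyl-8-oxabicyclo[3.2.1]oct-6-en-3-one (2-methyl syn to the O bridge) | C[C@]12CC(=O)[C@H](C)[C@H](O1)C=C2 | intermediate
6 | (R)-but-3-ene-1,2-diol | OC[C@H](O)C=C | starting material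
7 | (R)-2-hydroxybut-3-en-1-yl trifluoromethanesulfonate | FC(F)(F)S(=O)(=O)OC[C@H](O)C=C | intermediate
8 | (R)-2-[(tert-butyldimethylsilyl)oxy]but-3-en-1-yl trifluoromethanesulfonate | FC(F)(F)S(=O)(=O)OC[C@H](O[Si](C)(C)C(C)(C)C)C=C | intermediate
9 | dilithium enolate–alkoxide of 6-hydroxy-3,7-dimethylcyclohepta-2,4-dien-1-one (racemic; one enantiomer drawn) | [Li+].[Li+].[O-][C@@H]1C=CC(C)=CC([O-])=C1C | intermediate
10 | lithium (1R,7S)-7-{(2S)-2-[(tert-butyldimethylsilyl)oxy]but-3-en-1-yl}-4,7-dimethyl-6-oxocyclohepta-2,4-dien-1-olate (1:1 with the 1S,7R ring isomer) | [Li+].[O-][C@@H]1C=CC(C)=CC(=O)[C@@]1(C)C[C@H](O[Si](C)(C)C(C)(C)C)C=C | intermediate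
11 | (1R,7S)-7-{(2S)-2-[(tert-butyldimethylsilyl)oxy]but-3-en-1-yl}-4,7-dimethyl-6-oxocyclohepta-2,4-dien-1-yl methanesulfonate; methyl and mesylate cis (1:1 with the 1S,7R ring isomer) | CS(=O)(=O)O[C@@H]1C=CC(C)=CC(=O)[C@@]1(C)C[C@H](O[Si](C)(C)C(C)(C)C)C=C | intermediate
12 | (1R,7S)-7-{(2S)-2-[(tert-butyldimethylsilyl)oxy]-3-oxopropyl}-4,7-dimethyl-6-oxocyclohepta-2,4-dien-1-yl methanesulfonate (and 1S,7R ring isomer) | CS(=O)(=O)O[C@@H]1C=CC(C)=CC(=O)[C@@]1(C)C[C@H](O[Si](C)(C)C(C)(C)C)C=O | intermediate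
13 | methyl acrylate | C=CC(=O)OC | starting material
14 | methyl (4S)-4-[(tert-butyldimethylsilyl)oxy]-3-hydroxy-5-[(1S,7R)-7-(mesyloxy)-1,4-dimethyl-2-oxocyclohepta-3,5-dien-1-yl]-2-methylidenepentanoate (both C3 epimers; and 1R,7S ring isomer) | CS(=O)(=O)O[C@@H]1C=CC(C)=CC(=O)[C@@]1(C)C[C@H](O[Si](C)(C)C(C)(C)C)C(O)C(=C)C(=O)OC | intermediate
15 | methyl (2Z,4S)-2-(bromomethyl)-4-[(tert-butyldimethylsilyl)oxy]-5-[(1S,7R)-7-(mesyloxy)-1,4-dimethyl-2-oxocyclohepta-3,5-dien-1-yl]pent-2-enoate (and 1R,7S ring isomer) | CS(=O)(=O)O[C@@H]1C=CC(C)=CC(=O)[C@@]1(C)C[C@H](O[Si](C)(C)C(C)(C)C)/C=C(\CBr)C(=O)OC | intermediate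
16 | bromozinc alkoxide of the cis-fused bicyclo[5.3.0]decadiene: C6–OZnBr and C10–Me cis, C7 acrylate trans to C8–OTBS, C1–OMs cis to C10–Me | CS(=O)(=O)O[C@@H]1C=CC(C)=C[C@]2(O[Zn]Br)[C@@]1(C)C[C@H](O[Si](C)(C)C(C)(C)C)[C@H]2C(=C)C(=O)OC | intermediate
17 | methyl 2-[(1R,2S,4E,6Z,8Z)-2-[(tert-butyldimethylsilyl)oxy]-4,8-dimethyl-10-oxocyclodeca-4,6,8-trien-1-yl]prop-2-enoate (germacrane 7R,8S) | COC(=O)C(=C)[C@H]1C(=O)/C=C(C)\C=C/C=C(C)/C[C@@H]1O[Si](C)(C)C(C)(C)C | intermediate
18 | (6R,7S,8S)-6-hydroxy analogue of 17 (allylic alcohol methyl ester) | COC(=O)C(=C)[C@H]1[C@H](O)/C=C(C)\C=C/C=C(C)/C[C@@H]1O[Si](C)(C)C(C)(C)C | intermediate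
19 | (6R,7S,8S)-8-[(tert-butyldimethylsilyl)oxy]germacra-1(10)E,2Z,4Z,11(13)-tetraen-12,6-olide (trans-fused lactone) | C=C1C(=O)O[C@@H]2/C=C(C)\C=C/C=C(C)/C[C@H](O[Si](C)(C)C(C)(C)C)[C@@H]12 | intermediate
20 | (6R,7R,8S)-8-hydroxygermacra-1(10)E,2Z,4Z,11(13)-tetraen-12,6-olide | C=C1C(=O)O[C@@H]2/C=C(C)\C=C/C=C(C)/C[C@H](O)[C@@H]12 | intermediate
21 | (E)-2-methylbut-2-en-1-ol | C/C=C(\C)CO | starting material
22 | [(2R,3R)-2,3-dimethyloxiran-2-yl]methanol | OC[C@@]1(C)O[C@@H]1C | intermediate
23 | (2S,3R)-2,3-dimethyloxirane-2-carboxylic acid | OC(=O)[C@@]1(C)O[C@@H]1C | intermediate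
24 | (6R,7R,8R)-8-{[(2S,3R)-2,3-dimethyloxirane-2-carbonyl]oxy}germacra-1(10)E,2Z,4Z,11(13)-tetraen-12,6-olide | C=C1C(=O)O[C@@H]2/C=C(C)\C=C/C=C(C)/C[C@@H](OC(=O)[C@@]3(C)O[C@@H]3C)[C@@H]12 | intermediate
25 | CNP0122107.1, the (1R,10R)-epoxide of 24 (1R,6R,7R,8R,10R; side chain 2S,3R) | C=C1C(=O)O[C@@H]2/C=C(C)\C=C/[C@H]3O[C@]3(C)C[C@@H](OC(=O)[C@@]3(C)O[C@@H]3C)[C@@H]12 | target

**Step count:** 14 steps in total. Longest linear sequence: 11 steps (1 → 25 through steps 1, 2, 4–10, 13, 14).

**Three steps most likely to fail**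

Step 4. The bridge opening from a bicyclic enolate has poor orbital overlap, and the quaternary C-alkylation with a β-branched triflate may be slow or give O-alkylation. The fallback builds the quaternary centre before the ring is opened and opens the bridge with a Lewis acid. It sets out from 4 and returns at 11. The kinetic lithium enolate of 4 is alkylated with triflate 8 to give the mono-alkylated bicyclic ketone F1. Equilibration to the more substituted potassium enolate (KH, THF) and methylation on the exo face gives the quaternary ketone F2, with methyl syn to the oxygen bridge. TMSOTf/Et3N opens the bridge at the tertiary C–O bond to the ring-opened trimethylsilyl ether F3. K2CO3/MeOH frees the alcohol F4, and MsCl/Et3N gives 11.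

Step 8 (the proposed new method). The zinc alkoxide may lactonise onto the ester or be too weak a donor to fragment, and ionisation of the mesylate could erode the E geometry. The fallback separates the two events as a classical Wharton fragmentation of an isolated 1,3-diol monosulfonate. It sets out from 10 and returns at 17. Alkoxide 10 is quenched with Et3SiCl instead of MsCl to give the triethylsilyl ether F5. The reagents of steps 5–7 then give the aldehyde F6, the Baylis–Hillman adduct F7 and the allylic bromide F8. Indium in THF/H2O closes the five-membered ring to the isolable tertiary alcohol F9. Buffered TBAF/AcOH removes only the triethylsilyl group to give the diol F10. MsCl/Et3N at −40 °C sulfonylates the secondary hydroxyl to the monomesylate F11, which is treated at once with KOt-Bu to fragment to 17.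

Step 13. Mitsunobu inversion at a hindered ring carbinol with a hindered acid may be slow or give elimination. The fallback is a sulfonate displacement; it sets out from 20 and returns at 24. MsCl/Et3N gives the C8 mesylate F12, which is displaced with inversion by the caesium salt of 23 (Cs2CO3, 18-crown-6, DMF, 50 °C) to give 24.

**Further compounds**
F1 | step 4 | rac-ring 2-{(2S)-2-[(tert-butyldimethylsilyl)oxy]but-3-en-1-yl}-5-methyl-8-oxabicyclo[3.2.1]oct-6-en-3-one (side arm syn to the O bridge) | C[C@]12CC(=O)[C@H](C[C@H](O[Si](C)(C)C(C)(C)C)C=C)[C@H](O1)C=C2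
F2 | step 4 | 2-{(2S)-2-[(tert-butyldimethylsilyl)oxy]but-3-en-1-yl}-2,5-dimethyl-8-oxabicyclo[3.2.1]oct-6-en-3-one (2-methyl syn to the O bridge) | C[C@]12CC(=O)[C@@](C)(C[C@H](O[Si](C)(C)C(C)(C)C)C=C)[C@H](O1)C=C2
F3 | step 4 | trimethylsilyl ether of the ring-opened hydroxy dienone | C[Si](C)(C)O[C@@H]1C=CC(C)=CC(=O)[C@@]1(C)C[C@H](O[Si](C)(C)C(C)(C)C)C=C
F4 | step 4 | (6R,7S)-7-{(2S)-2-[(tert-butyldimethylsilyl)oxy]but-3-en-1-yl}-6-hydroxy-3,7-dimethylcyclohepta-2,4-dien-1-one (and ring isomer) | O[C@@H]1C=CC(C)=CC(=O)[C@@]1(C)C[C@H](O[Si](C)(C)C(C)(C)C)C=C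
F5 | step 8 | triethylsilyl ether analogue of 11 | CC[Si](CC)(CC)O[C@@H]1C=CC(C)=CC(=O)[C@@]1(C)C[C@H](O[Si](C)(C)C(C)(C)C)C=C
F6 | step 8 | triethylsilyl ether analogue of aldehyde 12 | CC[Si](CC)(CC)O[C@@H]1C=CC(C)=CC(=O)[C@@]1(C)C[C@H](O[Si](C)(C)C(C)(C)C)C=O
F7 | step 8 | triethylsilyl ether analogue of Baylis–Hillman adduct 14 | CC[Si](CC)(CC)O[C@@H]1C=CC(C)=CC(=O)[C@@]1(C)C[C@H](O[Si](C)(C)C(C)(C)C)C(O)C(=C)C(=O)OC
F8 | step 8 | triethylsilyl ether analogue of bromide 15 | CC[Si](CC)(CC)O[C@@H]1C=CC(C)=CC(=O)[C@@]1(C)C[C@H](O[Si](C)(C)C(C)(C)C)/C=C(\CBr)C(=O)OC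
F9 | step 8 | cis-fused bicyclic tertiary alcohol (C1–OTES, C8–OTBS, methyl ester) | CC[Si](CC)(CC)O[C@@H]1C=CC(C)=C[C@]2(O)[C@@]1(C)C[C@H](O[Si](C)(C)C(C)(C)C)[C@H]2C(=C)C(=O)OC
F10 | step 8 | bicyclic 1,3-diol (C1–OH secondary, C6–OH tertiary) | O[C@@H]1C=CC(C)=C[C@]2(O)[C@@]1(C)C[C@H](O[Si](C)(C)C(C)(C)C)[C@H]2C(=C)C(=O)OC
F11 | step 8 | C1 monomesylate of F10 | CS(=O)(=O)O[C@@H]1C=CC(C)=C[C@]2(O)[C@@]1(C)C[C@H](O[Si](C)(C)C(C)(C)C)[C@H]2C(=C)C(=O)OC
F12 | step 13 | (6R,7S,8S)-8-(methylsulfonyloxy)germacra-1(10)E,2Z,4Z,11(13)-tetraen-12,6-olide | C=C1C(=O)O[C@@H]2/C=C(C)\C=C/C=C(C)/C[C@H](OS(C)(=O)=O)[C@@H]12
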